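Atom labels used throughout: the ring of the target is O1, C2 (carries the arylethyl chain), C3, C4 (acetoxy), C5, C6 (aryl); the two side-chain carbons on C2 are C1′ and C2′ (C2′ is benzylic). The same labels are kept for the open-chain precursors. Ar = 3,4-bis(benzyloxy)-5-methoxyphenyl, Ar′ = 4-(benzyloxy)-3-methoxyphenyl.

## The problem

Target 18 is a 2,4,6-trisubstituted tetrahydropyran. C6 carries a 3,4-dihydroxy-5-methoxyphenyl group, C2 a 2-(4-hydroxy-3-methoxyphenyl)ethyl chain and C4 an acetoxy group. All three stereocentres are S, which places the C2 and C6 substituents cis (both equatorial) and the C4 acetate axial, trans to both. The seven-carbon chain C6–C5–C4–C3–C2–C1′–C2′ between the two arenes has to be built and then closed through O1. In the open chain the C6 and C4 oxygens are 1,3-syn, so C6 can control C4. C2 lies across the ring oxygen and needs its own source of control. The axial C4 oxygen is the less stable epimer and is best brought in from an acyclic syn-1,3-diol and not made by a late reduction. The C6–O1 bond is a benzylic ether para to an oxygen substituent, so it ionises with acid and can be hydrogenolysed. The free catechol and guaiacol rings are oxidation-prone, and the acetate will not survive base or hydride, so the phenols stay benzylated to the last step and the acetate goes on late. The enabling feature is that C2 is bonded to O1 and to C1′, and C2′ is benzylic. A C1′=C2′ styrene on C2 can therefore arise by allylic transposition from a C2′ carbinol, which sets C2 by 1,3-chirality transfer, and the styrene is erased in the same hydrogenation that frees the phenols.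

## Retrosynthesis

**18 back to 16.** The three O–CH2Ph bonds are cut, the C1′–C2′ bond is desaturated and the acetyl group is removed, giving acetate 17 and then alcohol 16. One hydrogenation then serves as deprotection and as removal of the alkene left by the key step. Acetylation must precede it, because free phenols would be acylated as well. The forward reaction has to spare the benzylic C6–O1 bond.

**16 back to 15.** The O1–C2 bond is cut with transposition of the alkene, giving (E)-triol 15 with hydroxyls on C6, C4 and C2′. The neighbouring cuts are weaker. Closing O1–C6 would go through a benzylic cation and give up control at C6. An oxa-Michael closure onto a C2′ ketone would leave a carbonyl to delete. Any ring C–C cut leaves the C4 oxygen to be adjusted afterwards. Triol 15 is acyclic and carries both ring oxygens at the right level and configuration. The forward reaction must be a syn SN2′ displacement. Working it through on the conformer in which the C2′–H bond eclipses the alkene shows that the (R)-carbinol delivers O1 to the correct face of C2 with an E styrene. The (S)-carbinol would have to choose between a 2,6-trans ring and a Z alkene.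

**15 back to 10 and 11.** The two silyl groups are put back (14), then the C1′–C2′ bond is cut to give terminal alkyne 10 and aldehyde 11. Hydroboration, boron-to-zinc exchange and ligand-controlled addition make the E alkene and the C2′ carbinol in one operation. The neighbouring sequence (acetylide addition, oxidation, asymmetric ynone reduction, trans reduction) costs four steps and asks a reduction catalyst to tell an aryl from an alkynyl substituent. The forward reaction needs Re-face addition to 11. The diol is protected as silyl ethers because they can be removed by fluoride, whereas acid would ionise C2′.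

**10 back to 7 and 8.** The silyl groups are removed (9), then the C2–C3 bond is cut to give epoxy alcohol 7 and acetylide 8. Opening a terminal epoxide at its CH2 group does not touch the C4 stereocentre and supplies C2 and C1′ as a terminal alkyne ready for the next step.

**7 back to 4.** The C4–O bond is cut. The epoxide comes from cyclic iodocarbonate 6, which comes from tert-butyl carbonate 5 of homoallylic alcohol 4. The iodocyclisation relays the C6 configuration to C4 through a six-membered chair, which is the most reliable way to a syn-1,3-diol from a single carbinol. A second reagent-controlled addition to a β-oxygenated aldehyde is the alternative and is kept as the fallback.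

**4 back to 2 and 3, and 2 back to 1.** The C5–C6 bond is cut to give aldehyde 2 and allylboronate 3. A chiral phosphoric acid sets C6, the stereocentre from which C4 is derived. Aldehyde 2 is the dibenzyl ether of commercial 1.

## Roads not taken

Alternative 1: The cut is at C3–C4 and C4–C5, with C4 supplied as a dithiane carbon. Lithiated 2-(tert-butyldimethylsilyl)-1,3-dithiane A1 would open the racemic aryl oxirane A2 (from 2) at its CH2 terminus. A 1,4-shift of silicon from carbon to the new alkoxide would regenerate the anion, which would open the enantiopure oxirane A3 (from 11) to give A4 in one flask.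
- Merits: the whole C6–C2′ backbone is assembled in one operation from three small pieces. Only C2 has to be set by an asymmetric method, because C6 is meant to be fixed later by a thermodynamically controlled closure through the benzylic cation.
- Weak points: A4 is still four operations from the acetate (sulfur removal, ring closure, reduction of the C4 ketone with a bulky hydride, acetylation). Unmasking a dithiane calls for thiophilic or oxidising reagents in a molecule with two very electron-rich arenes. The p-alkoxy oxirane A2 is prone to rearrange or to open at the benzylic carbon. The axial C4 oxygen rests on one late reduction.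
- Comparison: this road is at least as short as the chosen one (about ten or eleven steps in the longest line) and uses one catalyst-controlled stereochemical step where the chosen plan uses three. The chosen plan sets against it a C4 oxygen carried at the correct level and configuration from the acyclic syn-diol, a ring closure that is stereospecific as well as thermodynamically favoured, and no sulfur.

Alternative 2: The cut is at C5–C6, after O1–C6 has been made as an acetal. Hydroxy acid A5 (from 11) and aldehyde 2 would be condensed to the cis-dioxanone A6, and its carbonyl methylenated with Cp2TiMe2 to the enol acetal A7. Me2AlCl would open A7 to an aluminium enolate and an aryl-stabilised oxocarbenium ion, which recombine through a chair to the 2,6-cis ketone A8.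
- Merits: aldehyde 2 is used directly and the two halves are joined late. The trioxygenated ring makes the ionisation easy. Only one stereocentre (in A5) needs an asymmetric step. The longest line is probably about two steps shorter than in the chosen plan.
- Weak points: the same electron-rich ring makes the acetal carbon labile during formation of A6 and during the titanium methylenation. A stoichiometric aluminium Lewis acid has to be used next to three benzyl ethers. C4 must again be reduced from the equatorial side with LiBH(s-Bu)3 to obtain the axial alcohol.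
- Comparison: in step count and convergence this road is better. The chosen plan offers a neutral, catalytic ring closure and an axial C4–O bond fixed by substrate-controlled iodocyclisation. Its price is a longer linear sequence and an enantioselective step spent on C2′, a stereocentre that is later erased.

Alternative 3: The cut is at C2–C3. The β-alkoxy enone iodide A9 (reachable from epoxy alcohol 7 and aldehyde 11) would be treated with Bu3SnH and a radical initiator. The primary C3 radical adds 6-exo to the oxygen-bearing alkene carbon and gives A10.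
- Merits: radical additions to β-alkoxy enones are reliably 2,6-cis. The conditions are neutral and tolerate electron-rich arenes and benzylic ethers. C4 and C6 come from the same iodocarbonate chemistry as in the chosen plan, and no stereocentre at C2′ is needed.
- Weak points: the side chain arrives as an aryl ketone, one oxidation level too high. The C2′ carbonyl must be removed in a dedicated operation on a β-alkoxy ketone that can undergo retro-Michael opening. The silyl ether must be exchanged for the acetate, and stoichiometric tin is used. From 7 the count comes to roughly fourteen steps.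
- Comparison: this road matches the chosen one in stereocontrol at C2 and avoids an asymmetric step at C2′. The chosen plan is shorter because its leftover unsaturation disappears in the final hydrogenation without an extra step.

Key step: step 10

Assumption: 4-(benzyloxy)-3-methoxybenzaldehyde (11, otherwise one benzylation from vanillin), lithium acetylide–ethylenediamine complex (8), both antipodes of the TRIP phosphoric acid and both antipodes of 3-exo-morpholinoisoborneol (MIB) are taken as purchasable.

## Route

Step 1
Reactants: 1 3,4-dihydroxy-5-methoxybenzaldehyde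
Product: 2 3,4-bis(benzyloxy)-5-methoxybenzaldehyde
Conditions: BnBr, K2CO3, DMF, 60 °C
Reagents that add atoms: benzyl bromide, BrCc1ccccc1
Why: Williamson ether synthesis on both phenols; the aldehyde is inert, and benzyl is chosen because it is removed in the final hydrogenation.

Step 2
Reactants: 2 3,4-bis(benzyloxy)-5-methoxybenzaldehyde; 3 allylboronic acid pinacol ester
Product: 4 (1S)-1-[3,4-bis(benzyloxy)-5-methoxyphenyl]but-3-en-1-ol
Conditions: (S)-TRIP phosphoric acid (5 mol%), toluene, −30 °C
Reagents that add atoms: none
Why: Chiral phosphoric acid-catalysed allylboration of an aryl aldehyde through a closed six-membered chair transition state. The (R)-acid is the one that sends the allyl group to the Re face of aryl aldehydes, so the (S)-acid should give Si-face attack and the (S)-carbinol, which becomes C6.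

Step 3
Reactants: 4 (1S)-1-[3,4-bis(benzyloxy)-5-methoxyphenyl]but-3-en-1-ol
Product: 5 tert-butyl (1S)-1-[3,4-bis(benzyloxy)-5-methoxyphenyl]but-3-en-1-yl carbonate
Conditions: Boc2O, DMAP (cat.), MeCN, rt
Reagents that add atoms: di-tert-butyl dicarbonate, CC(C)(C)OC(=O)OC(=O)OC(C)(C)C
Why: DMAP-catalysed acylation of a secondary alcohol; it installs the carbonate oxygen nucleophile for the next step and leaves the stereocentre untouched.

Step 4
Reactants: 5 tert-butyl (1S)-1-[3,4-bis(benzyloxy)-5-methoxyphenyl]but-3-en-1-yl carbonate
Product: 6 (4R,6S)-6-[3,4-bis(benzyloxy)-5-methoxyphenyl]-4-(iodomethyl)-1,3-dioxan-2-one (4,6-cis)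
Conditions: IBr, toluene, −85 °C
Reagents that add atoms: iodine monobromide, IBr
Why: Iodocarbonate cyclisation: the iodonium ion is opened 6-exo by the carbonyl oxygen with loss of the tert-butyl cation. At low temperature a chair with both substituents equatorial should give the 4,6-cis carbonate, so C4 is set syn to C6 by 1,3-induction.

Step 5
Reactants: 6 (4R,6S)-6-[3,4-bis(benzyloxy)-5-methoxyphenyl]-4-(iodomethyl)-1,3-dioxan-2-one
Product: 7 (1S)-1-[3,4-bis(benzyloxy)-5-methoxyphenyl]-2-[(2R)-oxiran-2-yl]ethan-1-ol
Conditions: K2CO3, MeOH, 0 °C to rt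
Reagents that add atoms: none
Why: Methanolysis of the carbonate frees the C4 alkoxide, which displaces iodide (intramolecular Williamson closure) without breaking the C4–O bond; the benzylic hydroxyl is released in the same operation.

Step 6
Reactants: 7 (1S)-1-[3,4-bis(benzyloxy)-5-methoxyphenyl]-2-[(2R)-oxiran-2-yl]ethan-1-ol; 8 lithium acetylide–ethylenediamine complex
Product: 9 (1S,3S)-1-[3,4-bis(benzyloxy)-5-methoxyphenyl]hex-5-yne-1,3-diol
Conditions: DMSO, rt (8 in excess), then aq NH4Cl
Reagents that add atoms: none
Why: SN2 opening of a terminal epoxide at its CH2 carbon by acetylide in DMSO. The excess reagent first deprotonates the free hydroxyl, C4 is not involved, and the terminal alkyne is obtained directly.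

Step 7
Reactants: 9 (1S,3S)-1-[3,4-bis(benzyloxy)-5-methoxyphenyl]hex-5-yne-1,3-diol
Product: 10 (1S,3S)-1-[3,4-bis(benzyloxy)-5-methoxyphenyl]-1,3-bis[(tert-butyldimethylsilyl)oxy]hex-5-yne
Conditions: TBSCl, imidazole, DMF, 40 °C
Reagents that add atoms: tert-butyldimethylsilyl chloride, CC(C)(C)[Si](C)(C)Cl
Why: Silylation of both secondary alcohols; the silyl ethers tolerate borane and organozinc reagents and can later be removed with fluoride under non-acidic conditions.

Step 8
Reactants: 10 (1S,3S)-1-[3,4-bis(benzyloxy)-5-methoxyphenyl]-1,3-bis[(tert-butyldimethylsilyl)oxy]hex-5-yne; 11 4-(benzyloxy)-3-methoxybenzaldehyde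
Product: 14 (1R,2E,5S,7S)-7-[3,4-bis(benzyloxy)-5-methoxyphenyl]-1-[4-(benzyloxy)-3-methoxyphenyl]-5,7-bis[(tert-butyldimethylsilyl)oxy]hept-2-en-1-ol, via (E)-alkenyl(dicyclohexyl)borane 12 (not isolated), via (E)-alkenyl(methyl)zinc 13 (not isolated)
Conditions: Cy2BH, toluene, 0 °C to rt; Me2Zn, −78 °C; (+)-MIB (5 mol%), then 11, −20 to 0 °C; aq NH4Cl
Reagents that add atoms: dicyclohexylborane, C1CCCCC1BC1CCCCC1 (boron and cyclohexyl groups stay in 12 only, one hydrogen stays in 14); dimethylzinc, C[Zn]C (zinc and one methyl stay in 13 only)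
Why: syn-Hydroboration of the terminal alkyne gives the (E)-alkenylborane, boron-to-zinc exchange retains the geometry, and amino-alcohol-catalysed alkenylzinc addition to the aryl aldehyde forms the C1′–C2′ bond. The (−)-ligand sends alkyl and alkenyl groups to the Si face of aryl aldehydes, so (+)-MIB should give Re-face addition and the (R)-carbinol at C2′; the existing stereocentres are remote, so the catalyst should control the outcome.

Step 9
Reactants: 14 the bis-silyl ether from step 8
Product: 15 (1S,3S,5E,7R)-1-[3,4-bis(benzyloxy)-5-methoxyphenyl]-7-[4-(benzyloxy)-3-methoxyphenyl]hept-5-ene-1,3,7-triol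
Conditions: TBAF, THF, 0 °C to rt
Reagents that add atoms: none
Why: Fluoride-mediated cleavage of both silyl ethers; the basic, non-acidic medium should leave the ionisable aryl allyl carbinol and the E alkene untouched.

Step 10
Reactants: 15 (1S,3S,5E,7R)-1-[3,4-bis(benzyloxy)-5-methoxyphenyl]-7-[4-(benzyloxy)-3-methoxyphenyl]hept-5-ene-1,3,7-triol
Product: 16 (2R,4S,6S)-6-[3,4-bis(benzyloxy)-5-methoxyphenyl]-2-[(E)-2-(4-benzyloxy-3-methoxyphenyl)ethenyl]oxan-4-ol (2,6-cis, hydroxyl axial)
Conditions: PdCl2(MeCN)2 (10 mol%), THF, 0 °C
Reagents that add atoms: none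
Why: PdCl2(MeCN)2 (divalent palladium) should bind the C2=C1′ alkene on the face that carries the C2′ hydroxyl, the C6 hydroxyl then adds to C2 on that same face, and syn β-elimination of the palladium hydroxide across C1′–C2′ releases the (E)-styrene and the catalyst, a net syn SN2′ displacement of hydroxide. The closest known reaction type is the PdCl2(MeCN)2-catalysed cyclisation of hydroxy allylic alcohols to 2-alkenyl tetrahydropyrans with 1,3-chirality transfer. The ring closes 6-exo-trig through O1–C2. The new stereocentre C2 is controlled by the C2′ carbinol: with the C2′–H bond eclipsing the alkene (the conformer free of allylic 1,3-strain, and the one that leads to the E product), the (R)-carbinol exposes the alkene face that gives the C2 configuration of 16. This facial demand coincides with the chair-like transition state that keeps the C6 aryl and the C2 alkenyl groups equatorial and the C4 hydroxyl axial, so chirality transfer and ring conformation reinforce each other, and the 2,6-cis product is also the more stable one. The step needs attack by the C6 hydroxyl and not by the C4 hydroxyl (which would give an oxetane and is not expected), and it needs the electron-rich C2′ carbinol not to ionise; the neutral catalyst at 0 °C and the absence of any Brønsted acid are meant to secure this.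

Step 11
Reactants: 16 the tetrahydropyranol from step 10
Product: 17 (2R,4S,6S)-6-[3,4-bis(benzyloxy)-5-methoxyphenyl]-2-[(E)-2-(4-benzyloxy-3-methoxyphenyl)ethenyl]oxan-4-yl acetate
Conditions: Ac2O, pyridine, DMAP (cat.), CH2Cl2, rt
Reagents that add atoms: acetic anhydride, CC(=O)OC(C)=O
Why: DMAP-catalysed acetylation of the only free hydroxyl; it is done before debenzylation so that no phenol is acylated.

Step 12
Reactants: 17 the acetate from step 11
Product: 18 (2S,4S,6S)-6-(3,4-dihydroxy-5-methoxyphenyl)-2-[2-(4-hydroxy-3-methoxyphenyl)ethyl]oxan-4-yl acetate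
Conditions: H2 (1 atm), 10% Pd/C, EtOAc, rt
Reagents that add atoms: none
Why: Heterogeneous catalytic hydrogenation should saturate the styrene and hydrogenolyse the three aryl benzyl ethers, which cleave much faster than the dialkyl benzylic C6–O1 ether in neutral solvent. No stereocentre is touched; C2 becomes S only through a change in substituent priority.

## Compound list

1 | 3,4-dihydroxy-5-methoxybenzaldehyde | COc1cc(C=O)cc(O)c1O | starting material
2 | 3,4-bis(benzyloxy)-5-methoxybenzaldehyde | COc1cc(C=O)cc(OCc2ccccc2)c1OCc1ccccc1 | intermediate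
3 | allylboronic acid pinacol ester | C=CCB1OC(C)(C)C(C)(C)O1 | starting material
4 | (1S)-1-[3,4-bis(benzyloxy)-5-methoxyphenyl]but-3-en-1-ol | C=CC[C@H](O)c1cc(OC)c(OCc2ccccc2)c(OCc2ccccc2)c1 | intermediate
5 | tert-butyl (1S)-1-[3,4-bis(benzyloxy)-5-methoxyphenyl]but-3-en-1-yl carbonate | C=CC[C@H](OC(=O)OC(C)(C)C)c1cc(OC)c(OCc2ccccc2)c(OCc2ccccc2)c1 | intermediate
6 | (4R,6S)-6-[3,4-bis(benzyloxy)-5-methoxyphenyl]-4-(iodomethyl)-1,3-dioxan-2-one | IC[C@H]1C[C@@H](c2cc(OC)c(OCc3ccccc3)c(OCc3ccccc3)c2)OC(=O)O1 | intermediate
7 | (1S)-1-[3,4-bis(benzyloxy)-5-methoxyphenyl]-2-[(2R)-oxiran-2-yl]ethan-1-ol | O[C@@H](C[C@@H]1CO1)c1cc(OC)c(OCc2ccccc2)c(OCc2ccccc2)c1 | intermediate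
8 | lithium acetylide–ethylenediamine complex | [Li]C#C.NCCN | starting material
9 | (1S,3S)-1-[3,4-bis(benzyloxy)-5-methoxyphenyl]hex-5-yne-1,3-diol | C#CC[C@H](O)C[C@H](O)c1cc(OC)c(OCc2ccccc2)c(OCc2ccccc2)c1 | intermediate
10 | (1S,3S)-1-[3,4-bis(benzyloxy)-5-methoxyphenyl]-1,3-bis[(tert-butyldimethylsilyl)oxy]hex-5-yne | C#CC[C@H](O[Si](C)(C)C(C)(C)C)C[C@H](O[Si](C)(C)C(C)(C)C)c1cc(OC)c(OCc2ccccc2)c(OCc2ccccc2)c1 | intermediate
11 | 4-(benzyloxy)-3-methoxybenzaldehyde | COc1cc(C=O)ccc1OCc1ccccc1 | starting material
12 | dicyclohexyl[(1E,4S,6S)-6-Ar-4,6-bis(tert-butyldimethylsilyloxy)hex-1-en-1-yl]borane | C1CCCCC1B(/C=C/C[C@H](O[Si](C)(C)C(C)(C)C)C[C@H](O[Si](C)(C)C(C)(C)C)c1cc(OC)c(OCc2ccccc2)c(OCc2ccccc2)c1)C1CCCCC1 | intermediate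
13 | methyl[(1E,4S,6S)-6-Ar-4,6-bis(tert-butyldimethylsilyloxy)hex-1-en-1-yl]zinc | C[Zn]/C=C/C[C@H](O[Si](C)(C)C(C)(C)C)C[C@H](O[Si](C)(C)C(C)(C)C)c1cc(OC)c(OCc2ccccc2)c(OCc2ccccc2)c1 | intermediate
14 | (1R,2E,5S,7S)-7-[3,4-bis(benzyloxy)-5-methoxyphenyl]-1-[4-(benzyloxy)-3-methoxyphenyl]-5,7-bis[(tert-butyldimethylsilyl)oxy]hept-2-en-1-ol | COc1cc([C@H](O)/C=C/C[C@H](O[Si](C)(C)C(C)(C)C)C[C@H](O[Si](C)(C)C(C)(C)C)c2cc(OCc3ccccc3)c(OCc3ccccc3)c(OC)c2)ccc1OCc1ccccc1 | intermediate
15 | (1S,3S,5E,7R)-1-[3,4-bis(benzyloxy)-5-methoxyphenyl]-7-[4-(benzyloxy)-3-methoxyphenyl]hept-5-ene-1,3,7-triol | COc1cc([C@H](O)/C=C/C[C@H](O)C[C@H](O)c2cc(OCc3ccccc3)c(OCc3ccccc3)c(OC)c2)ccc1OCc1ccccc1 | intermediate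
16 | (2R,4S,6S)-6-[3,4-bis(benzyloxy)-5-methoxyphenyl]-2-[(E)-2-(4-benzyloxy-3-methoxyphenyl)ethenyl]oxan-4-ol | COc1cc(/C=C/[C@H]2C[C@H](O)C[C@@H](c3cc(OCc4ccccc4)c(OCc4ccccc4)c(OC)c3)O2)ccc1OCc1ccccc1 | intermediate
17 | (2R,4S,6S)-6-[3,4-bis(benzyloxy)-5-methoxyphenyl]-2-[(E)-2-(4-benzyloxy-3-methoxyphenyl)ethenyl]oxan-4-yl acetate | COc1cc(/C=C/[C@H]2C[C@H](OC(C)=O)C[C@@H](c3cc(OCc4ccccc4)c(OCc4ccccc4)c(OC)c3)O2)ccc1OCc1ccccc1 | intermediate
18 | (2S,4S,6S)-6-(3,4-dihydroxy-5-methoxyphenyl)-2-[2-(4-hydroxy-3-methoxyphenyl)ethyl]oxan-4-yl acetate | COc1cc(CC[C@H]2C[C@H](OC(C)=O)C[C@@H](c3cc(O)c(O)c(OC)c3)O2)ccc1O | target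

## Step count and risks

Total: 12 steps. Longest linear sequence: 12 steps (1 to 18); 3, 8 and 11 enter as purchased materials.

**Step 10 (key step).** The most likely failure is ionisation of the C2′ carbinol (allylic and para to a benzyloxy group) by the Lewis-acidic metal. That would erode the stereospecific transfer, with partial loss of 2,6-cis and E control, or lead to elimination to a diene. Fallback: an oxa-Michael ring closure that needs no C2′ carbinol. It sets out from 14. Oxidation of the allylic alcohol with MnO2 gives the (2E,5S,7S)-1-Ar′-7-Ar-5,7-bis(silyloxy)hept-2-en-1-one F1. TBAF removes both silyl groups, and the freed C6 hydroxyl adds to the enone under thermodynamic control to give the 2,6-cis tetrahydropyranyl ketone with axial hydroxyl F2. Acetylation gives the keto acetate F3. Hydrogenation over Pd/C in ethanol with acetic acid should take the p-oxygenated aryl ketone to the methylene group through the benzylic alcohol and cleave the benzyl ethers, returning to the route at 18.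

**Step 4.** Competing electrophilic iodination of the trialkoxy arene, or ionisation of the benzylic carbonate under IBr, may divert material from the cyclisation. Fallback: from 4, silylation gives the (S)-silyl ether F4. Lemieux–Johnson cleavage (OsO4 cat., NaIO4, 2,6-lutidine) gives the (3S)-3-aryl-3-silyloxypropanal F5. Propargylation with allenylboronic acid pinacol ester under the same (S)-configured phosphoric acid should give the (1S,3S)-1-silyloxyhex-5-yn-3-ol F6 by reagent control. Silylation of F6 returns to the route at 10.

**Step 8.** Facial selectivity may be insufficient with the electron-rich, poorly electrophilic aldehyde, or methyl transfer from zinc may compete. The resulting C2′ epimer would cyclise to the 2,6-trans or Z product. Fallback: from 10, catalytic asymmetric alkynylation of 11 (Me2Zn with the ProPhenol ligand antipode that delivers to the Re face) gives the (1S,5S,7S)-propargylic alcohol F7. Hydroxyl-directed trans-hydroalumination with NaAlH2(OCH2CH2OMe)2 in THF then returns to the route at 14.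

**Step 12.** Over-reduction is the risk: hydrogenolysis of the allylic C2–O1 bond before the styrene is saturated, or of the benzylic C6–O1 bond. Fallback: from 17, diimide (from 2-nitrobenzenesulfonohydrazide and Et3N) saturates the alkene without any hydrogenolysis and gives the saturated tribenzyl ether acetate F8. A short hydrogenolysis over Pd/C then removes only the aryl benzyl ethers and returns to the route at 18.

## Further compounds

F1 | step 10 | (2E,5S,7S)-7-[3,4-bis(benzyloxy)-5-methoxyphenyl]-1-[4-(benzyloxy)-3-methoxyphenyl]-5,7-bis[(tert-butyldimethylsilyl)oxy]hept-2-en-1-one | COc1cc(C(=O)/C=C/C[C@H](O[Si](C)(C)C(C)(C)C)C[C@H](O[Si](C)(C)C(C)(C)C)c2cc(OCc3ccccc3)c(OCc3ccccc3)c(OC)c2)ccc1OCc1ccccc1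
F2 | step 10 | 1-[4-(benzyloxy)-3-methoxyphenyl]-2-[(2R,4S,6S)-6-[3,4-bis(benzyloxy)-5-methoxyphenyl]-4-hydroxyoxan-2-yl]ethan-1-one | COc1cc(C(=O)C[C@H]2C[C@H](O)C[C@@H](c3cc(OCc4ccccc4)c(OCc4ccccc4)c(OC)c3)O2)ccc1OCc1ccccc1
F3 | step 10 | (2R,4S,6S)-6-[3,4-bis(benzyloxy)-5-methoxyphenyl]-2-{2-[4-(benzyloxy)-3-methoxyphenyl]-2-oxoethyl}oxan-4-yl acetate | COc1cc(C(=O)C[C@H]2C[C@H](OC(C)=O)C[C@@H](c3cc(OCc4ccccc4)c(OCc4ccccc4)c(OC)c3)O2)ccc1OCc1ccccc1
F4 | step 4 | (1S)-1-[3,4-bis(benzyloxy)-5-methoxyphenyl]-1-[(tert-butyldimethylsilyl)oxy]but-3-ene | C=CC[C@H](O[Si](C)(C)C(C)(C)C)c1cc(OC)c(OCc2ccccc2)c(OCc2ccccc2)c1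
F5 | step 4 | (3S)-3-[3,4-bis(benzyloxy)-5-methoxyphenyl]-3-[(tert-butyldimethylsilyl)oxy]propanal | O=CC[C@H](O[Si](C)(C)C(C)(C)C)c1cc(OC)c(OCc2ccccc2)c(OCc2ccccc2)c1
F6 | step 4 | (1S,3S)-1-[3,4-bis(benzyloxy)-5-methoxyphenyl]-1-[(tert-butyldimethylsilyl)oxy]hex-5-yn-3-ol | C#CC[C@H](O)C[C@H](O[Si](C)(C)C(C)(C)C)c1cc(OC)c(OCc2ccccc2)c(OCc2ccccc2)c1
F7 | step 8 | (1S,5S,7S)-7-[3,4-bis(benzyloxy)-5-methoxyphenyl]-1-[4-(benzyloxy)-3-methoxyphenyl]-5,7-bis[(tert-butyldimethylsilyl)oxy]hept-2-yn-1-ol | COc1cc([C@H](O)C#CC[C@H](O[Si](C)(C)C(C)(C)C)C[C@H](O[Si](C)(C)C(C)(C)C)c2cc(OCc3ccccc3)c(OCc3ccccc3)c(OC)c2)ccc1OCc1ccccc1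
F8 | step 12 | (2S,4S,6S)-6-[3,4-bis(benzyloxy)-5-methoxyphenyl]-2-{2-[4-(benzyloxy)-3-methoxyphenyl]ethyl}oxan-4-yl acetate | COc1cc(CC[C@H]2C[C@H](OC(C)=O)C[C@@H](c3cc(OCc4ccccc4)c(OCc4ccccc4)c(OC)c3)O2)ccc1OCc1ccccc1
A1 | alternative 1 | 2-(tert-butyldimethylsilyl)-1,3-dithiane | CC(C)(C)[Si](C)(C)C1SCCCS1
A2 | alternative 1 | 2-[3,4-bis(benzyloxy)-5-methoxyphenyl]oxirane (racemic) | COc1cc(C2CO2)cc(OCc2ccccc2)c1OCc1ccccc1
A3 | alternative 1 | (2S)-2-{2-[4-(benzyloxy)-3-methoxyphenyl]ethyl}oxirane | COc1cc(CC[C@H]2CO2)ccc1OCc1ccccc1
A4 | alternative 1 | dithiane-masked 1-aryl-1-silyloxy-5-hydroxy-7-arylheptan-3-one (5S; benzylic centre uncontrolled) | COc1cc(CC[C@H](O)CC2(CC(O[Si](C)(C)C(C)(C)C)c3cc(OCc4ccccc4)c(OCc4ccccc4)c(OC)c3)SCCCS2)ccc1OCc1ccccc1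
A5 | alternative 2 | (3S)-5-[4-(benzyloxy)-3-methoxyphenyl]-3-hydroxypentanoic acid | COc1cc(CC[C@H](O)CC(O)=O)ccc1OCc1ccccc1
A6 | alternative 2 | cis-2-[3,4-bis(benzyloxy)-5-methoxyphenyl]-6-{2-[4-(benzyloxy)-3-methoxyphenyl]ethyl}-1,3-dioxan-4-one | O=C1C[C@H](CCc2ccc(OCc3ccccc3)c(OC)c2)O[C@H](c2cc(OC)c(OCc3ccccc3)c(OCc3ccccc3)c2)O1
A7 | alternative 2 | cis-2-[3,4-bis(benzyloxy)-5-methoxyphenyl]-6-{2-[4-(benzyloxy)-3-methoxyphenyl]ethyl}-4-methylidene-1,3-dioxane | C=C1C[C@H](CCc2ccc(OCc3ccccc3)c(OC)c2)O[C@H](c2cc(OC)c(OCc3ccccc3)c(OCc3ccccc3)c2)O1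
A8 | alternative 2 | 2,6-cis-6-[3,4-bis(benzyloxy)-5-methoxyphenyl]-2-{2-[4-(benzyloxy)-3-methoxyphenyl]ethyl}oxan-4-one | COc1cc(CC[C@H]2CC(=O)C[C@@H](c3cc(OCc4ccccc4)c(OCc4ccccc4)c(OC)c3)O2)ccc1OCc1ccccc1
A9 | alternative 3 | (E)-β-alkoxy enone iodide: 1-[4-(benzyloxy)-3-methoxyphenyl]-3-{(1S,3R)-1-[3,4-bis(benzyloxy)-5-methoxyphenyl]-3-[(tert-butyldimethylsilyl)oxy]-4-iodobutoxy}prop-2-en-1-one | COc1cc(C(=O)/C=C/O[C@@H](C[C@H](CI)O[Si](C)(C)C(C)(C)C)c2cc(OCc3ccccc3)c(OCc3ccccc3)c(OC)c2)ccc1OCc1ccccc1
A10 | alternative 3 | 2,6-cis-tetrahydropyran with axial C4 silyloxy group and aroylmethyl group on C2 | COc1cc(C(=O)C[C@H]2C[C@H](O[Si](C)(C)C(C)(C)C)C[C@@H](c3cc(OCc4ccccc4)c(OCc4ccccc4)c(OC)c3)O2)ccc1OCc1ccccc1
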